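A direct plan would acylate 1,2,3,5-tetramethoxybenzene A1, with loss of one ortho methyl group, to the 2-hydroxy-3,4,6-trimethoxyacetophenone A2 and oxidise A2 to the arylglyoxal A3.
It would mono-methylate 3,4,5-trihydroxybenzaldehyde A4 to 3,5-dihydroxy-4-methoxybenzaldehyde A5.
A carbene-catalysed cross-benzoin of A5 onto A3 with cyclodehydration would give the 5,7,8-trimethoxyflavonol A6, and cleavage of its 5-methyl ether would end the plan.
The union would be the weakest step: an acyl anion equivalent would have to form beside three free phenols and prefer the glyoxal to a second aldehyde, without close precedent.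
The mono-methylation would be weak because three phenols of similar acidity compete and over-alkylation is hard to stop.
The final demethylation would be weak because the 3-hydroxy-4-keto chelate and the crowded 8-methoxy group compete with the 5-methoxy group for the Lewis acid.

**Strategy.** The route rests on building ring A last, by benzannulation of a preformed 2-aryl-3-benzyloxy-4-pyranone (rings B and C). The four contiguous ring A carbons C5(OH)–C6(H)–C7(OMe)–C8(OMe) map one-to-one onto a methyl semisquarate adduct: thermal 4π opening of the 4-methoxycyclobutenone at pyranone C6 and 6π closure of the dienylketene onto C5 forge the C4a–C5 bond and deliver ring A with the 5-OH free and every other ring A oxygen already in its final form. No ether is cleaved selectively, no phenol is methylated selectively, and no carbene coupling beside free phenols is needed; benzyl ethers carry the 3-, 3'- and 5'-oxygens to a single closing hydrogenolysis.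

Key step: step 6

Remark: the target is achiral; the stereocentres of 8, 11, 14, 15 and 17 are formed racemic and are all lost before the end, so no stereocontrol is required. Compounds 1, 4 and 10 are taken as catalogue compounds.

**Step 1**
Reactants: 1 methyl 3,5-dihydroxy-4-methoxybenzoate
Product: 3 3,5-bis(benzyloxy)-4-methoxybenzoic acid, via dibenzyl ether methyl ester 2 (not isolated)
Conditions: BnBr (2.3 equiv), K2CO3 (3 equiv), DMF, 60 °C; then 4 M NaOH, MeOH, 60 °C; 2 M HCl to pH 2
Reagents that add atoms: benzyl bromide, BrCc1ccccc1; sodium hydroxide, [Na+].[OH-]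
Why: Williamson O-benzylation of both phenols (the 4-oxygen is already a methyl ether, so no selectivity is needed), followed by saponification of the methyl ester in the same flask.

**Step 2**
Reactants: 4 2-(benzyloxy)-N-methoxy-N-methylacetamide
Product: 6 (E)-1-(benzyloxy)-4-methoxybut-3-en-2-one, via 1-(benzyloxy)but-3-yn-2-one 5 (not isolated)
Conditions: HC≡CMgBr (1.4 equiv), THF, 0 °C; cold 1 M HCl quench, extraction; crude 5, MeOH, DABCO (10 mol%), 0 °C → rt
Reagents that add atoms: ethynylmagnesium bromide, C#C[Mg]Br; methanol, CO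
Why: Weinreb ketone synthesis stops at the ynone because the magnesium chelate survives until the acidic quench (which also keeps the liberated amine protonated), and amine-catalysed conjugate addition of methanol to the terminal ynone should give the thermodynamically preferred (E)-β-methoxy enone.

**Step 3**
Reactants: 3 3,5-bis(benzyloxy)-4-methoxybenzoic acid; 6 (E)-1-(benzyloxy)-4-methoxybut-3-en-2-one
Product: 9 3-(benzyloxy)-2-[3,5-bis(benzyloxy)-4-methoxyphenyl]-4H-pyran-4-one, via aroyl chloride 7 (not isolated), via 1,3-diketone 8 (not isolated)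
Conditions: 3, (COCl)2 (1.3 equiv), DMF (cat.), CH2Cl2, 0 °C → rt, evaporate; 6 (2.1 equiv), LiN(SiMe3)2 (2.1 equiv), THF, −78 °C, then 7, −78 → 0 °C; then CF3CO2H (6 equiv), CH2Cl2, rt
Reagents that add atoms: none
Why: Claisen-type C-acylation of the only enolisable position of 6 (the benzyloxymethylene) by 7, with the second equivalent of enolate acting as base for the more acidic diketone, then acid-promoted 6-endo oxa-Michael addition of the aroyl enol oxygen to the β-methoxy enone and loss of methanol, the established γ-pyranone synthesis from β-methoxy enone enolates and acid chlorides.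

**Step 4**
Reactants: 10 dimethyl squarate (3,4-dimethoxycyclobut-3-ene-1,2-dione)
Product: 12 3-methoxycyclobut-3-ene-1,2-dione, via hydroxycyclobutenone 11 (not isolated)
Conditions: LiAlH(O-t-Bu)3 (1.05 equiv), THF, −78 → −20 °C; then 6 M HCl, CH2Cl2, 0 °C → rt
Reagents that add atoms: water, O
Why: Mono-reduction of one carbonyl group by the bulky hydride, then acid-promoted allylic transposition and hydrolysis with loss of methanol, the standard preparation of alkyl semisquarates.

**Step 5**
Reactants: 9 3-(benzyloxy)-2-[3,5-bis(benzyloxy)-4-methoxyphenyl]-4H-pyran-4-one; 12 3-methoxycyclobut-3-ene-1,2-dione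
Product: 15 3-(benzyloxy)-2-[3,5-bis(benzyloxy)-4-methoxyphenyl]-6-(1,2-dimethoxy-4-oxocyclobut-2-en-1-yl)-4H-pyran-4-one (racemic), via 6-lithiopyranone 13 (not isolated), via lithium alkoxide 14 (not isolated)
Conditions: lithium 2,2,6,6-tetramethylpiperidide (1.2 equiv, from 2,2,6,6-tetramethylpiperidine, n-BuLi), THF, −78 °C, 20 min; 12 (1.3 equiv), −78 °C; MeOTf (1.3 equiv), −78 → −40 °C; aq. NaHCO3
Reagents that add atoms: methyl trifluoromethanesulfonate, COS(=O)(=O)C(F)(F)F
Why: Kinetic deprotonation by the hindered amide at C6–H, the sp2 C–H next to the ring oxygen (as in the C2 metalation of chromones; C5–H α to the carbonyl is less acidic), 1,2-addition of the α-oxyvinyllithium to the ketone-like carbonyl of 12 (the one flanked by C–OMe; the other is a deactivated vinylogous ester) and O-methylation of the tertiary lithium alkoxide in the flask; the new quaternary centre is racemic and is destroyed in step 6.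

**Step 6**
Reactants: 15 3-(benzyloxy)-2-[3,5-bis(benzyloxy)-4-methoxyphenyl]-6-(1,2-dimethoxy-4-oxocyclobut-2-en-1-yl)-4H-pyran-4-one
Product: 18 3-(benzyloxy)-2-[3,5-bis(benzyloxy)-4-methoxyphenyl]-5-hydroxy-7,8-dimethoxy-4H-chromen-4-one, via dienylketene 16 (not isolated), via 4aH-chromene-4,5-dione 17 (not isolated)
Conditions: degassed PhMe (0.01 M), 110 °C, argon
Reagents that add atoms: none
Why: Thermal conrotatory 4π electrocyclic opening of the cyclobutenone (cleavage of the C(=O)–C(OMe) bond) should give dienylketene 16, in which by torquoselectivity the donor methoxy group has rotated outward and the pyranonyl group inward, cis to the ketene. The ketene carbon then closes onto pyranone C5 by a 6π electrocyclisation (the only ring formed, six-membered ring A, closed at the C4a–C5 carbon–carbon bond), and dienone 17, whose C4a–H lies between two carbonyl groups, should tautomerise at once to the chelated phenol, which makes the sequence irreversible. The closest known reaction type is the thermal ring expansion of 4-aryl-, 4-heteroaryl- and 4-alkenyl-4-alkoxycyclobutenones to mono-protected hydroquinones (squarate benzannulation). No stereocentre remains, since the racemic centres of 15 and 17 are lost on aromatisation. The selectivity needed is regiochemical and is secured by the substrate: carbon closure can only reach C5 (the other neighbour of C6 is the ring oxygen, whose addition to the ketene would be reversible and unproductive), and the placement of 5-OH, 6-H, 7-OMe and 8-OMe follows directly from the positions of C=O, CH, C–OMe and C(OMe) in 15.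

**Step 7**
Reactants: 18 3-(benzyloxy)-2-[3,5-bis(benzyloxy)-4-methoxyphenyl]-5-hydroxy-7,8-dimethoxy-4H-chromen-4-one
Product: 19 2-(3,5-dihydroxy-4-methoxyphenyl)-3,5-dihydroxy-7,8-dimethoxy-4H-chromen-4-one (target)
Conditions: H2 (1 atm), 10% Pd/C, THF/MeOH (1:1), rt
Reagents that add atoms: none
Why: Hydrogenolysis of the three benzyl ethers (two aryl, one enol) over palladium on carbon; the methyl ethers, the chelated 5-OH and the chromone double bond should be untouched at 1 atm and room temperature.

## Compound list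

1 | methyl 3,5-dihydroxy-4-methoxybenzoate | COC(=O)c1cc(O)c(OC)c(O)c1 | starting material
2 | methyl 3,5-bis(benzyloxy)-4-methoxybenzoate | COC(=O)c1cc(OCc2ccccc2)c(OC)c(OCc2ccccc2)c1 | intermediate (not isolated)
3 | 3,5-bis(benzyloxy)-4-methoxybenzoic acid | OC(=O)c1cc(OCc2ccccc2)c(OC)c(OCc2ccccc2)c1 | intermediate
4 | 2-(benzyloxy)-N-methoxy-N-methylacetamide | CON(C)C(=O)COCc1ccccc1 | starting material
5 | 1-(benzyloxy)but-3-yn-2-one | C#CC(=O)COCc1ccccc1 | intermediate (not isolated)
6 | (E)-1-(benzyloxy)-4-methoxybut-3-en-2-one | CO/C=C/C(=O)COCc1ccccc1 | intermediate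
7 | 3,5-bis(benzyloxy)-4-methoxybenzoyl chloride | ClC(=O)c1cc(OCc2ccccc2)c(OC)c(OCc2ccccc2)c1 | intermediate (not isolated)
8 | (E)-1-[3,5-bis(benzyloxy)-4-methoxyphenyl]-2-(benzyloxy)-5-methoxypent-4-ene-1,3-dione (racemic) | CO/C=C/C(=O)C(OCc1ccccc1)C(=O)c1cc(OCc2ccccc2)c(OC)c(OCc2ccccc2)c1 | intermediate (not isolated)
9 | 3-(benzyloxy)-2-[3,5-bis(benzyloxy)-4-methoxyphenyl]-4H-pyran-4-one | O=c1ccoc(-c2cc(OCc3ccccc3)c(OC)c(OCc3ccccc3)c2)c1OCc1ccccc1 | intermediate
10 | dimethyl squarate (3,4-dimethoxycyclobut-3-ene-1,2-dione) | COC1=C(OC)C(=O)C1=O | starting material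
11 | 4-hydroxy-2,3-dimethoxycyclobut-2-en-1-one (racemic) | COC1=C(OC)C(O)C1=O | intermediate (not isolated)
12 | 3-methoxycyclobut-3-ene-1,2-dione | COC1=CC(=O)C1=O | intermediate
13 | {5-(benzyloxy)-6-[3,5-bis(benzyloxy)-4-methoxyphenyl]-4-oxo-4H-pyran-2-yl}lithium | [Li]c1cc(=O)c(OCc2ccccc2)c(-c2cc(OCc3ccccc3)c(OC)c(OCc3ccccc3)c2)o1 | intermediate (not isolated)
14 | lithium 1-{5-(benzyloxy)-6-[3,5-bis(benzyloxy)-4-methoxyphenyl]-4-oxo-4H-pyran-2-yl}-2-methoxy-4-oxocyclobut-2-en-1-olate (racemic) | [Li+].[O-]C1(C(=O)C=C1OC)c1cc(=O)c(OCc2ccccc2)c(-c2cc(OCc3ccccc3)c(OC)c(OCc3ccccc3)c2)o1 | intermediate (not isolated)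
15 | 3-(benzyloxy)-2-[3,5-bis(benzyloxy)-4-methoxyphenyl]-6-(1,2-dimethoxy-4-oxocyclobut-2-en-1-yl)-4H-pyran-4-one (racemic) | COC1=CC(=O)C1(OC)c1cc(=O)c(OCc2ccccc2)c(-c2cc(OCc3ccccc3)c(OC)c(OCc3ccccc3)c2)o1 | intermediate
16 | 3-(benzyloxy)-2-[3,5-bis(benzyloxy)-4-methoxyphenyl]-6-[(1Z)-1,2-dimethoxy-4-oxobuta-1,3-dien-1-yl]-4H-pyran-4-one | O=C=C/C(OC)=C(OC)\c1cc(=O)c(OCc2ccccc2)c(-c2cc(OCc3ccccc3)c(OC)c(OCc3ccccc3)c2)o1 | intermediate (not isolated)
17 | 3-(benzyloxy)-2-[3,5-bis(benzyloxy)-4-methoxyphenyl]-7,8-dimethoxy-4H-chromene-4,5(4aH)-dione (racemic) | COC1=CC(=O)C2C(=O)C(OCc3ccccc3)=C(-c3cc(OCc4ccccc4)c(OC)c(OCc4ccccc4)c3)OC2=C1OC | intermediate (not isolated)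
18 | 3-(benzyloxy)-2-[3,5-bis(benzyloxy)-4-methoxyphenyl]-5-hydroxy-7,8-dimethoxy-4H-chromen-4-one | COc1cc(O)c2c(=O)c(OCc3ccccc3)c(-c3cc(OCc4ccccc4)c(OC)c(OCc4ccccc4)c3)oc2c1OC | intermediate
19 | 2-(3,5-dihydroxy-4-methoxyphenyl)-3,5-dihydroxy-7,8-dimethoxy-4H-chromen-4-one (achiral) | COc1cc(O)c2c(=O)c(O)c(-c3cc(O)c(OC)c(O)c3)oc2c1OC | target

Total step count: 7. Longest linear sequence: 5 steps (step 1 or step 2, then steps 3, 5, 6 and 7); step 4 is a one-step side branch.

## Steps most likely to fail

**Step 5.** The deprotonation may be unselective (C5–H, whose anion could open the ring by β-elimination of the ring oxygen, or a benzylic C–H), or the lithio species may decay before it is trapped. The fallback sets out from 9 and fixes the metalation site through a halide. Compound 9 would be zincated at C6 with (2,2,6,6-tetramethylpiperidyl)zinc chloride–lithium chloride, (C9H18N)ZnCl·LiCl, in THF at 25 °C; this base metalates chromones next to the ring oxygen when no Lewis acid is added and gives a stable organozinc. Iodolysis with I2 would give 3-(benzyloxy)-2-[3,5-bis(benzyloxy)-4-methoxyphenyl]-6-iodo-4H-pyran-4-one F1. Iodine–lithium exchange on F1 with n-BuLi at −100 °C would then generate 13 at a defined position within seconds, and the route is rejoined at 13 (addition of 12, then MeOTf, to 15).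

**Step 6.** The ketene may be diverted before it closes (dimerisation or capture by adventitious nucleophiles), or the methyl ether may open only at temperatures at which the enol benzyl ether degrades. The fallback sets out from 14 and uses the free carbinol, whose hydroxyl is the stronger outward-rotating donor and the best-precedented substrate. Quenching 14 with aqueous NH4Cl instead of MeOTf would give 3-(benzyloxy)-2-[3,5-bis(benzyloxy)-4-methoxyphenyl]-6-(1-hydroxy-2-methoxy-4-oxocyclobut-2-en-1-yl)-4H-pyran-4-one F2. Thermolysis of F2 in degassed p-xylene under argon should give the hydroquinone 3-(benzyloxy)-2-[3,5-bis(benzyloxy)-4-methoxyphenyl]-5,8-dihydroxy-7-methoxy-4H-chromen-4-one F3. F3 would be methylated at once with MeI (1.05 equiv) and K2CO3 in acetone under argon at the unchelated 8-OH; the 5-OH is held in the hydrogen bond to the C4 carbonyl. The route is rejoined at 18.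

**Step 3.** O-acylation or double acylation of the α-alkoxy enolate may compete with C-acylation. The fallback sets out from 7 and replaces the acylation by an aldol addition and oxidation. Reduction of 7 with LiAlH(O-t-Bu)3 in THF at −78 °C would give 3,5-bis(benzyloxy)-4-methoxybenzaldehyde F4. Aldol addition of the lithium enolate of 6 (LiN(SiMe3)2, THF, −78 °C) to F4 would give (E)-1-[3,5-bis(benzyloxy)-4-methoxyphenyl]-2-(benzyloxy)-1-hydroxy-5-methoxypent-4-en-3-one F5 as a diastereomer mixture. Oxidation of F5 with Dess–Martin periodinane would give 8, where the route is rejoined (CF3CO2H to 9).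

## Further compounds

F1 | step 5 | 3-(benzyloxy)-2-[3,5-bis(benzyloxy)-4-methoxyphenyl]-6-iodo-4H-pyran-4-one | Ic1cc(=O)c(OCc2ccccc2)c(-c2cc(OCc3ccccc3)c(OC)c(OCc3ccccc3)c2)o1
F2 | step 6 | 3-(benzyloxy)-2-[3,5-bis(benzyloxy)-4-methoxyphenyl]-6-(1-hydroxy-2-methoxy-4-oxocyclobut-2-en-1-yl)-4H-pyran-4-one (racemic) | COC1=CC(=O)C1(O)c1cc(=O)c(OCc2ccccc2)c(-c2cc(OCc3ccccc3)c(OC)c(OCc3ccccc3)c2)o1
F3 | step 6 | 3-(benzyloxy)-2-[3,5-bis(benzyloxy)-4-methoxyphenyl]-5,8-dihydroxy-7-methoxy-4H-chromen-4-one | COc1cc(O)c2c(=O)c(OCc3ccccc3)c(-c3cc(OCc4ccccc4)c(OC)c(OCc4ccccc4)c3)oc2c1O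
F4 | step 3 | 3,5-bis(benzyloxy)-4-methoxybenzaldehyde | O=Cc1cc(OCc2ccccc2)c(OC)c(OCc2ccccc2)c1
F5 | step 3 | (E)-1-[3,5-bis(benzyloxy)-4-methoxyphenyl]-2-(benzyloxy)-1-hydroxy-5-methoxypent-4-en-3-one (racemic, diastereomer mixture) | CO/C=C/C(=O)C(OCc1ccccc1)C(O)c1cc(OCc2ccccc2)c(OC)c(OCc2ccccc2)c1
A1 | direct plan | 1,2,3,5-tetramethoxybenzene | COc1cc(OC)c(OC)c(OC)c1
A2 | direct plan | 1-(2-hydroxy-3,4,6-trimethoxyphenyl)ethan-1-one | CC(=O)c1c(OC)cc(OC)c(OC)c1O
A3 | direct plan | 2-(2-hydroxy-3,4,6-trimethoxyphenyl)-2-oxoacetaldehyde | O=CC(=O)c1c(OC)cc(OC)c(OC)c1O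
A4 | direct plan | 3,4,5-trihydroxybenzaldehyde | O=Cc1cc(O)c(O)c(O)c1
A5 | direct plan | 3,5-dihydroxy-4-methoxybenzaldehyde | COc1c(O)cc(C=O)cc1O
A6 | direct plan | 2-(3,5-dihydroxy-4-methoxyphenyl)-3-hydroxy-5,7,8-trimethoxy-4H-chromen-4-one | COc1cc(OC)c2c(=O)c(O)c(-c3cc(O)c(OC)c(O)c3)oc2c1OC
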